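**Plan**
Numbering (daucane): C1 = methyl-bearing fusion carbon, C2/C3 = ring CH2, C4 = isopropyl carbinol, C5 = fusion CH, C6 = acyloxy CH, C7 = CH2, C8 = methyl carbinol, C9 = secondary carbinol, C10 = CH2. β is the face of the C1 methyl.
Cuts: first the O6–acyl bond. The trans-diol then goes back to the 8α,9α-epoxide, the 8-ene and the 8-methyl-9-ketone. Next C8–C9 and C7–C8 are cut together (CH–CH3 leaves as diazoethane), then C6–C7 (aldol), C4–iPr, C5–C6, C1–CH3 and C1–C10.
Enabling feature: in the seven-membered ring C1–C10–C9–C8–C7–C6–C5, C8 lies between oxygenated C9 and the C7 methylene. Deleting it leaves a chair cyclohexanone C1–C10–C9–C7–C6–C5 (C=O at C9, a CH2 on each side) trans-fused to the cyclopentane C1–C5, with 6α-O equatorial.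
Forward: the cyclopentane is bought as an enone and fully substituted, the six-membered ring closes by aldol addition, one carbon is inserted to give the seven-membered ring, and the epoxide, ester and diol come last.
Stereochemistry: C1 comes from a ligand-controlled conjugate methylation. C5, C4 and C6 follow by relay from C1 (anti attack, anti addition, equatorial aldol). C9 comes from a 6α-OH-directed epoxidation and C8 from its hydrolysis with inversion.

Key step: step 10

Remark: 2 (THF solution), 18 and 26 are taken as commercial, and the antipode of the NHC ligand that gives (R)-C1 is used.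

Step 1
Reactants: 1 3-ethoxycyclopent-2-en-1-one; 2 2-methylallylmagnesium chloride
Product: 4 3-(2-methylallyl)cyclopent-2-en-1-one, via chloromagnesium alkoxide 3 (not isolated)
Conditions: 2 (1.2 equiv), THF, 0 °C; then 1 M HCl, 0 °C, short contact
Reagents that add atoms: water O
Why: Stork–Danheiser enone synthesis, in which 1,2-addition of the allylic Grignard reagent to the vinylogous ester and cold acidic hydrolysis with loss of water should give the β-substituted enone, brief contact with cold dilute acid keeping the 1,1-disubstituted alkene out of conjugation and no stereocentre being formed.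

Step 2
Reactants: 4 3-(2-methylallyl)cyclopent-2-en-1-one; 5 trimethylaluminium
Product: 7 (R)-triethyl{[3-methyl-3-(2-methylallyl)cyclopent-1-en-1-yl]oxy}silane, via dimethylaluminium enolate 6 (not isolated)
Conditions: Cu(OTf)2 (5 mol %), chiral sulfonate-bearing bidentate NHC–Ag(I) complex (2.5 mol %), 5, THF, −78 °C; then TESOTf, −78 → −20 °C
Reagents that add atoms: triethylsilyl triflate CC[Si](CC)(CC)OS(=O)(=O)C(F)(F)F
Why: Copper/NHC-catalysed asymmetric conjugate addition of an alkylaluminium reagent to a β-substituted cyclopentenone is an established entry to all-carbon quaternary centres, the ligand choosing the enone face so that C1 becomes R, and the silyl triflate traps the aluminium enolate as the regiodefined C4=C5 enol ether.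

Step 3
Reactants: 7 (R)-silyl enol ether; 8 trimethyl orthoformate
Product: 9 (2S,3R)-2-(dimethoxymethyl)-3-methyl-3-(2-methylallyl)cyclopentan-1-one
Conditions: 8, TMSOTf (10 mol %), CH2Cl2, −78 °C
Reagents that add atoms: none
Why: Mukaiyama-type acetal aldol reaction, in which the dimethoxycarbenium ion from the orthoformate attacks the enol ether only at C5 and from the face opposite the bulkier methallyl arm on the neighbouring quaternary C1, placing C6 cis to the C1 methyl (5α-H), the arrangement also expected to be preferred on equilibration of this epimerisable centre.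

Step 4
Reactants: 9 β-keto acetal; 10 isopropylmagnesium chloride
Product: 11 (1R,2R,3R)-2-(dimethoxymethyl)-1-isopropyl-3-methyl-3-(2-methylallyl)cyclopentan-1-ol
Conditions: 10, LaCl3·2LiCl (1 equiv), THF, 0 °C; aq. NH4Cl
Reagents that add atoms: none
Why: Lanthanide-mediated Grignard 1,2-addition, which suppresses enolisation and β-hydride reduction of hindered cyclopentanones, should bring the isopropyl group in on the α face, anti to the adjacent β-oriented dimethoxymethyl group, so that C4 forms as the 4β-carbinol.

Step 5
Reactants: 11 tertiary carbinol acetal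
Product: 13 (1R,2R,5R)-2-isopropyl-5-methyl-5-(2-methylallyl)-2-[(triethylsilyl)oxy]cyclopentane-1-carbaldehyde, via methoxy lutidinium triflate 12 (not isolated)
Conditions: TESOTf (3.5 equiv), 2,6-lutidine (5 equiv), CH2Cl2, 0 °C → rt; then H2O
Reagents that add atoms: triethylsilyl triflate CC[Si](CC)(CC)OS(=O)(=O)C(F)(F)F; water O
Why: Silyl triflate with 2,6-lutidine silylates the tertiary carbinol and, in the known base-buffered acetal cleavage, converts the aldehyde acetal into a pyridinium salt that water hydrolyses at neutral pH, so the aldehyde appears with O4 already masked against retro-aldol cleavage and dehydration, with C5 unepimerised, and with the excess base intercepting the activated acetal before the pendant alkene can.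

Step 6
Reactants: 13 alkenyl aldehyde
Product: 15 (1R,2R,5R)-2-isopropyl-5-methyl-5-(2-oxopropyl)-2-[(triethylsilyl)oxy]cyclopentane-1-carbaldehyde, via secondary ozonide 14 (not isolated)
Conditions: O3, CH2Cl2, −78 °C; then Me2S, −78 °C → rt
Reagents that add atoms: ozone [O-][O+]=O
Why: Ozonolysis with reductive work-up cleaves the only C=C bond to the C9 methyl ketone and leaves the aldehyde, the silyl ether and the three stereocentres untouched.

Step 7
Reactants: 15 keto aldehyde
Product: 16 (1R,3aR,7S,7aS)-7-hydroxy-1-isopropyl-3a-methyl-1-[(triethylsilyl)oxy]octahydro-5H-inden-5-one (trans-hydrindan-9-one in daucane numbering; 6α-OH)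
Conditions: K2CO3 (0.3 equiv), MeOH, 0 °C → rt
Reagents that add atoms: none
Why: Reversible intramolecular aldol addition (6-enolendo-exo-trig, the only enolate/carbonyl pairing that gives an unstrained ring) of the C7 methyl-ketone enolate to the C6 aldehyde closes the chair ring trans-fused at C1–C5, and equilibration should place O6 equatorial (6α) because the axial epimer is syn-diaxial to the C1 methyl, while an equatorial hydroxyl is poorly aligned for E1cB dehydration.

Step 8
Reactants: 16 ketol
Product: 17 (1R,3aR,7S,7aS)-7-[(tert-butyldimethylsilyl)oxy]-1-isopropyl-3a-methyl-1-[(triethylsilyl)oxy]octahydro-5H-inden-5-one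
Conditions: TBSOTf, 2,6-lutidine, CH2Cl2, −78 → 0 °C
Reagents that add atoms: tert-butyldimethylsilyl triflate CC(C)(C)[Si](C)(C)OS(=O)(=O)C(F)(F)F
Why: Silyl triflate/lutidine silylation reaches hindered secondary alcohols at low temperature without provoking retro-aldol cleavage or β-elimination of the ketol.

Step 9
Reactants: 18 N-ethyl-N-nitrosourea
Product: 19 diazoethane (ethereal solution)
Conditions: 50% aq. KOH, Et2O, 0 °C; organic layer dried over KOH pellets and used at once
Reagents that add atoms: none
Why: Base-induced fragmentation of an N-alkyl-N-nitrosourea is the classical preparation of simple diazoalkanes.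

Step 10
Reactants: 17 trans-hydrindan-9-one; 19 diazoethane; 5 trimethylaluminium (promoter)
Product: 21 6α-(tert-butyldimethylsilyloxy)-4β-(triethylsilyloxy)daucan-9-one (1β-CH3 and 5α-H; 8α-CH3 epimer drawn), via diazonium aluminate betaine 20 (not isolated)
Conditions: 5 (1.2 equiv), CH2Cl2, −78 °C; then 19 in Et2O (2 equiv), −78 → −30 °C; aq. Rochelle salt
Reagents that add atoms: none
Why: Trimethylaluminium activates the C9 carbonyl, the nucleophilic carbon of diazoethane adds to give betaine 20, and the ring bond antiperiplanar to C–N2+ shifts as nitrogen leaves, so that CH(CH3) enters as C8 with formation of C8–C9 and C7–C8. This is the Lewis-acid-promoted Büchner–Curtius–Schlotterbeck homologation (a Tiffeneau–Demjanov-type 1,2-shift), well known for turning cyclohexanones into 2-alkylcycloheptanones, and it should stop after one insertion because the α-branched cycloheptanone is the less reactive ketone. The seven-membered ring is not closed end to end but arises by one-atom enlargement of the six-membered ring C1–C10–C9–C7–C6–C5, the cyclopentane and the trans fusion being spectators. C1, C4, C5 and C6 are not touched, and the new C8 centre follows the configuration of the diazonium carbon, stays epimerisable next to the ketone and is erased in step 11, so either epimer serves. The step needs migration of C7 and not C10: the axial C1 methyl forces attack at C9 from the equatorial α side, and in the betaine the C-methyl group should turn away from the neopentyl C10 flank, leaving the slim N2+ gauche to C10 and antiperiplanar to C7, in line with the rule that the less encumbered α-carbon migrates in these insertions. To support this, O6 is kept as an equatorial silyl ether, the least electron-withdrawing oxygen substituent and one misaligned for β-elimination, and O4 is capped so that neither the aluminium reagent nor diazoethane is consumed by a free carbinol.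

Step 11
Reactants: 21 8-methyl-9-ketone
Product: 22 6α-(tert-butyldimethylsilyloxy)-4β-(triethylsilyloxy)dauc-8-en-9-yl triflate
Conditions: Tf2O, 2,6-di-tert-butyl-4-methylpyridine, CH2Cl2, 0 °C → rt
Reagents that add atoms: triflic anhydride O=S(=O)(OS(=O)(=O)C(F)(F)F)C(F)(F)F
Why: O-Triflation of a ketone with triflic anhydride and a hindered pyridine gives the more substituted enol triflate, here the tetrasubstituted C8=C9 isomer rather than a C9=C10 alkene pressed against quaternary C1, and both C8 epimers converge.

Step 12
Reactants: 22 enol triflate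
Product: 23 6α-(tert-butyldimethylsilyloxy)-4β-(triethylsilyloxy)dauc-8-ene
Conditions: Pd(OAc)2 (5 mol %), PPh3 (10 mol %), HCO2H, n-Bu3N, DMF, 60 °C
Reagents that add atoms: none
Why: Palladium-catalysed formate reduction of an enol triflate replaces OTf by H with the double bond held in place, which gives the 8-ene without touching the silyl ethers.

Step 13
Reactants: 23 bis-silyl ether
Product: 24 dauc-8-ene-4β,6α-diol (jaeschkeanadiol)
Conditions: HF·pyridine, THF, 0 °C → rt
Reagents that add atoms: none
Why: Fluoride-mediated desilylation removes both silyl ethers in one operation, and the trisubstituted alkene and the tertiary carbinol tolerate the buffered reagent.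

Step 14
Reactants: 24 diol
Product: 25 8α,9α-epoxydaucane-4β,6α-diol
Conditions: VO(acac)2 (5 mol %), t-BuOOH (decane), CH2Cl2, 0 °C → rt
Reagents that add atoms: tert-butyl hydroperoxide CC(C)(C)OO
Why: Vanadium-catalysed hydroxyl-directed epoxidation, in which the homoallylic 6α-OH binds the peroxovanadium species and delivers oxygen to the α face of C8=C9, fixes the 9α-oxygen whatever the intrinsic facial bias of the ring.

Step 15
Reactants: 25 epoxy diol; 26 4-(benzyloxy)benzoyl chloride
Product: 27 8α,9α-epoxy-4β-hydroxydaucan-6α-yl 4-(benzyloxy)benzoate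
Conditions: 26, Et3N, DMAP (0.3 equiv), CH2Cl2, 0 °C → rt
Reagents that add atoms: none
Why: DMAP-catalysed acylation distinguishes the secondary 6α-OH from the unreactive tertiary 4β-OH, and the epoxide is inert to these mildly basic conditions.

Step 16
Reactants: 27 epoxy ester
Product: 28 4β,8β,9α-trihydroxydaucan-6α-yl 4-(benzyloxy)benzoate
Conditions: HClO4 (5 mol %), THF–H2O, 0 °C → rt
Reagents that add atoms: water O
Why: Acid-catalysed hydrolysis of a trisubstituted epoxide breaks the weaker tertiary C8–O bond with backside attack of water from the β face, so C8 is inverted to 8β-OH/8α-CH3 while C9 keeps its 9α-oxygen, and the α-oriented ester cannot compete for that face.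

Step 17
Reactants: 28 benzyl-protected triol ester
Product: 29 4β,8β,9α-trihydroxydaucan-6α-yl 4-hydroxybenzoate (target)
Conditions: H2 (1 atm), 10% Pd/C, EtOAc, rt
Reagents that add atoms: none
Why: Hydrogenolysis of the aryl benzyl ether is neutral and touches neither the benzoate ester nor the three carbinols.

**Compound list**
1 | 3-ethoxycyclopent-2-en-1-one | CCOC1=CC(=O)CC1 | starting material
2 | 2-methylallylmagnesium chloride | C=C(C)C[Mg]Cl | starting material
3 | chloromagnesium 3-ethoxy-1-(2-methylallyl)cyclopent-2-en-1-olate (racemic) | CCOC1=CC(CC(C)=C)(O[Mg]Cl)CC1 | intermediate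
4 | 3-(2-methylallyl)cyclopent-2-en-1-one | CC(=C)CC1=CC(=O)CC1 | intermediate
5 | trimethylaluminium | C[Al](C)C | starting material
6 | dimethylaluminium (R)-3-methyl-3-(2-methylallyl)cyclopent-1-en-1-olate | CC(=C)C[C@@]1(C)CCC(O[Al](C)C)=C1 | intermediate
7 | (R)-triethyl{[3-methyl-3-(2-methylallyl)cyclopent-1-en-1-yl]oxy}silane | CC(=C)C[C@@]1(C)CCC(O[Si](CC)(CC)CC)=C1 | intermediate
8 | trimethyl orthoformate | COC(OC)OC | starting material
9 | (2S,3R)-2-(dimethoxymethyl)-3-methyl-3-(2-methylallyl)cyclopentan-1-one | COC(OC)[C@H]1C(=O)CC[C@]1(C)CC(C)=C | intermediate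
10 | isopropylmagnesium chloride | CC(C)[Mg]Cl | starting material
11 | (1R,2R,3R)-2-(dimethoxymethyl)-1-isopropyl-3-methyl-3-(2-methylallyl)cyclopentan-1-ol | COC(OC)[C@H]1[C@](O)(C(C)C)CC[C@]1(C)CC(C)=C | intermediate
12 | 4-O-TES α-methoxy 2,6-dimethylpyridinium triflate at C6 (C6 unassigned) | COC([C@H]1[C@](O[Si](CC)(CC)CC)(C(C)C)CC[C@]1(C)CC(C)=C)[n+]2c(C)cccc2C.[O-]S(=O)(=O)C(F)(F)F | intermediate
13 | (1R,2R,5R)-2-isopropyl-5-methyl-5-(2-methylallyl)-2-[(triethylsilyl)oxy]cyclopentane-1-carbaldehyde | O=C[C@H]1[C@](O[Si](CC)(CC)CC)(C(C)C)CC[C@]1(C)CC(C)=C | intermediate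
14 | secondary ozonide of 13 (3-methyl-1,2,4-trioxolan-3-ylmethyl arm on C1) | O=C[C@H]1[C@](O[Si](CC)(CC)CC)(C(C)C)CC[C@]1(C)CC2(C)OCOO2 | intermediate
15 | (1R,2R,5R)-2-isopropyl-5-methyl-5-(2-oxopropyl)-2-[(triethylsilyl)oxy]cyclopentane-1-carbaldehyde | O=C[C@H]1[C@](O[Si](CC)(CC)CC)(C(C)C)CC[C@]1(C)CC(C)=O | intermediate
16 | (1R,3aR,7S,7aS)-7-hydroxy-1-isopropyl-3a-methyl-1-[(triethylsilyl)oxy]octahydro-5H-inden-5-one | CC(C)[C@]1(O[Si](CC)(CC)CC)CC[C@]2(C)CC(=O)C[C@H](O)[C@H]21 | intermediate
17 | (1R,3aR,7S,7aS)-7-[(tert-butyldimethylsilyl)oxy]-1-isopropyl-3a-methyl-1-[(triethylsilyl)oxy]octahydro-5H-inden-5-one | CC(C)[C@]1(O[Si](CC)(CC)CC)CC[C@]2(C)CC(=O)C[C@H](O[Si](C)(C)C(C)(C)C)[C@H]21 | intermediate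
18 | N-ethyl-N-nitrosourea | CCN(N=O)C(N)=O | starting material
19 | diazoethane | CC=[N+]=[N-] | intermediate
20 | 9β-(trimethylaluminato-oxy)-9α-(1-diazonioethyl) adduct of 17 (C8 unassigned) | CC(C)[C@]1(O[Si](CC)(CC)CC)CC[C@]2(C)C[C@](O[Al-](C)(C)C)(C(C)[N+]#N)C[C@H](O[Si](C)(C)C(C)(C)C)[C@H]21 | intermediate
21 | 6α-(tert-butyldimethylsilyloxy)-4β-(triethylsilyloxy)daucan-9-one (8α-CH3 drawn) | CC(C)[C@]1(O[Si](CC)(CC)CC)CC[C@]2(C)CC(=O)[C@H](C)C[C@H](O[Si](C)(C)C(C)(C)C)[C@H]21 | intermediate
22 | 6α-(tert-butyldimethylsilyloxy)-4β-(triethylsilyloxy)dauc-8-en-9-yl triflate | CC(C)[C@]1(O[Si](CC)(CC)CC)CC[C@]2(C)CC(OS(=O)(=O)C(F)(F)F)=C(C)C[C@H](O[Si](C)(C)C(C)(C)C)[C@H]21 | intermediate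
23 | 6α-(tert-butyldimethylsilyloxy)-4β-(triethylsilyloxy)dauc-8-ene | CC(C)[C@]1(O[Si](CC)(CC)CC)CC[C@]2(C)CC=C(C)C[C@H](O[Si](C)(C)C(C)(C)C)[C@H]21 | intermediate
24 | dauc-8-ene-4β,6α-diol (jaeschkeanadiol) | CC(C)[C@]1(O)CC[C@]2(C)CC=C(C)C[C@H](O)[C@H]21 | intermediate
25 | 8α,9α-epoxydaucane-4β,6α-diol | CC(C)[C@]1(O)CC[C@]2(C)C[C@@H]3O[C@]3(C)C[C@H](O)[C@H]21 | intermediate
26 | 4-(benzyloxy)benzoyl chloride | O=C(Cl)c1ccc(OCc2ccccc2)cc1 | starting material
27 | 8α,9α-epoxy-4β-hydroxydaucan-6α-yl 4-(benzyloxy)benzoate | CC(C)[C@]1(O)CC[C@]2(C)C[C@@H]3O[C@]3(C)C[C@H](OC(=O)c4ccc(OCc5ccccc5)cc4)[C@H]21 | intermediate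
28 | 4β,8β,9α-trihydroxydaucan-6α-yl 4-(benzyloxy)benzoate | CC(C)[C@]1(O)CC[C@]2(C)C[C@H](O)[C@@](C)(O)C[C@H](OC(=O)c3ccc(OCc4ccccc4)cc3)[C@H]21 | intermediate
29 | 4β,8β,9α-trihydroxydaucan-6α-yl 4-hydroxybenzoate | CC(C)[C@]1(O)CC[C@]2(C)C[C@H](O)[C@@](C)(O)C[C@H](OC(=O)c3ccc(O)cc3)[C@H]21 | target

**Step count**
Total: 17 steps. Longest linear sequence: 16 steps (1 → 29 through steps 1–8 and 10–17). Step 9 is a one-step side branch.

**Steps most likely to fail**

Step 10. Both α-carbons of the ketone are methylenes, and the β-oxygen at C6 lowers the migratory aptitude of C7. A competing shift of C10 could therefore erode the regioselectivity, and addition to a carbonyl shielded by the axial methyl could be slow.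
The fallback sets out from 17 and returns at 21. It fixes the regiochemistry by enolisation instead of by a migration.
- LDA with TMSCl present (THF, −78 °C) should remove the more accessible C7 proton and give the kinetic C7=C9 trimethylsilyl enol ether F1.
- Chloro(methyl)carbene (CH3CHCl2, n-BuLi, Et2O, −40 °C) should add to it to give the 8-chloro-8-methyl-9-siloxycyclopropane F2, in which C8 is already bonded to C7 and C9.
- Warming (toluene, Et3N, reflux) should break the C7–C9 bond in the halocyclopropane-to-allyl-cation manner, with loss of chloride and silicon, to give the ring-enlarged 8-methyl-7-en-9-one F3.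
- Hydrogenation of the enone (H2, Pd/C, EtOAc) leads back to 21.

Step 7. Three processes could compete with clean ketol formation: dehydration of the ketol, enolisation of the hindered aldehyde with expulsion of the C4 silyloxy group, and epimerisation at C5.
The fallback sets out from 13 and returns at 17. It closes the same C6–C7 bond without any base by a type II carbonyl-ene reaction.
- Methylaluminium bis(4-bromo-2,6-di-tert-butylphenoxide) (CH2Cl2, −78 °C) should join the alkene terminus to the aldehyde through an open transition state. This keeps O6 equatorial, away from the C1 methyl, and gives the 9-methylene trans-hydrindan-6α-ol F4.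
- TBSOTf/2,6-lutidine gives its silyl ether F5.
- Ozonolysis of the exocyclic methylene delivers 17.

Step 3. Facial discrimination between the methyl and methallyl groups on C1 may be too weak. That would erode the configuration at C5 and, by relay, at C4.
The fallback sets out from 7 and returns at 13. It uses a much larger one-carbon electrophile and a different aldehyde surrogate.
- 1,3-Dithian-2-ylium tetrafluoroborate (CH2Cl2, −78 °C) should give the 2-(1,3-dithian-2-yl) ketone F6, whose bulky substituent sharpens both the kinetic and the equilibrium preference for the position trans to the methallyl arm.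
- Isopropylmagnesium chloride with LaCl3·2LiCl gives the dithianyl carbinol F7.
- TESOTf/2,6-lutidine gives its triethylsilyl ether F8.
- Alkylative hydrolysis (MeI, CaCO3, aq. MeCN) releases aldehyde 13.

Further compounds
F1 | step 10 | C7=C9 trimethylsilyl enol ether of 17 | CC(C)[C@]1(O[Si](CC)(CC)CC)CC[C@]2(C)CC(O[Si](C)(C)C)=C[C@H](O[Si](C)(C)C(C)(C)C)[C@H]21
F2 | step 10 | 8-chloro-8-methyl-9-(trimethylsilyloxy)cyclopropane spanning C7–C8–C9 of 17 (new centres unassigned) | CC(C)[C@]1(O[Si](CC)(CC)CC)CC[C@]2(C)CC3(O[Si](C)(C)C)C(C)(Cl)C3[C@H](O[Si](C)(C)C(C)(C)C)[C@H]21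
F3 | step 10 | 6α-(tert-butyldimethylsilyloxy)-4β-(triethylsilyloxy)dauc-7-en-9-one | CC(C)[C@]1(O[Si](CC)(CC)CC)CC[C@]2(C)CC(=O)C(C)=C[C@H](O[Si](C)(C)C(C)(C)C)[C@H]21
F4 | step 7 | 9-methylene-4β-(triethylsilyloxy) trans-hydrindan-6α-ol (daucane numbering, C8 absent) | CC(C)[C@]1(O[Si](CC)(CC)CC)CC[C@]2(C)CC(=C)C[C@H](O)[C@H]21
F5 | step 7 | 6-O-TBS ether of F4 | CC(C)[C@]1(O[Si](CC)(CC)CC)CC[C@]2(C)CC(=C)C[C@H](O[Si](C)(C)C(C)(C)C)[C@H]21
F6 | step 3 | 2-(1,3-dithian-2-yl) analogue of 9 | C1(SCCCS1)[C@H]2C(=O)CC[C@]2(C)CC(C)=C
F7 | step 3 | 2-(1,3-dithian-2-yl) analogue of 11 | C1(SCCCS1)[C@H]2[C@](O)(C(C)C)CC[C@]2(C)CC(C)=C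
F8 | step 3 | 4-O-triethylsilyl ether of F7 | C1(SCCCS1)[C@H]2[C@](O[Si](CC)(CC)CC)(C(C)C)CC[C@]2(C)CC(C)=C
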